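The route cuts the C13–C14 bond. This is the threo pair of oxygenated carbons (C13 acetate, C14 lactone oxygen) shared by the 14-membered carbocycle and the cis-fused γ-lactone (C14–O–C16–C15–C1). Each of these carbons can be traced back to an aldehyde, so low-valent titanium joins them reductively. One operation closes the macrocycle, sets C13 and C14, and lets the C14 alkoxide acylate on the C16 methyl ester, leaving C13–OH free. The precursor is an open C13,C14-dialdehyde carrying the C16 ester, the E-C3=C4 alkene, the C8 exomethylene, C7–OTBS and the stereocentres C1, C7 and C12. It is assembled from three fragments. Methylenation, acetate exchange and epoxidation follow ring closure.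

Key step: step 17

Numbering and configuration: cembrane numbering is used throughout. C1 is the ring CH bearing C15–C17, C3–C4 is the oxirane with C18, C8=C19 is the exomethylene, C12 bears C20, and C14 is the lactone O–CH. The target is read as 1S,3R,4R,7R,12S,13R,14R, with an oxirane derived from the E-alkene.

Remark on the chemistry: stereocentres that are erased later are left unassigned. These are the oxirane/diol carbon in 11, 15 and 16, C7 in 19, and C15 in 30 and 31.

Step 1
Reactants: 1 hept-6-ynoic acid; 2 (S)-4-benzyl-1,3-oxazolidin-2-one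
Product: 4 (4S)-4-benzyl-3-(hept-6-ynoyl)-1,3-oxazolidin-2-one, via mixed pivalic anhydride 3 (not isolated)
Conditions: t-BuCOCl, Et3N, THF, −20 °C; then 2, LiCl, −20 °C → rt
Reagents that add atoms: none
Why: N-acylation of the oxazolidinone through a mixed anhydride should work because the bulky pivaloyl carbonyl diverts the LiCl-activated auxiliary to the heptynoyl carbonyl, and no stereocentre is touched.

Step 2
Reactants: 4 (4S)-4-benzyl-3-(hept-6-ynoyl)-1,3-oxazolidin-2-one
Product: 6 (4S)-4-benzyl-3-[(2S)-2-methylhept-6-ynoyl]-1,3-oxazolidin-2-one, via sodium Z-enolate 5 (not isolated)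
Conditions: NaN(SiMe3)2, THF, −78 °C; MeI, −78 → −40 °C
Reagents that add atoms: iodomethane, CI
Why: Evans asymmetric alkylation: the chelated Z-enolate is shielded on one face by the benzyl group, so MeI enters from the other face and sets C12 as S, while the less acidic alkyne C–H is left alone.

Step 3
Reactants: 6 (4S)-4-benzyl-3-[(2S)-2-methylhept-6-ynoyl]-1,3-oxazolidin-2-one
Product: 7 (2S)-2-methylhept-6-yn-1-ol
Conditions: LiBH4, Et2O–THF, 0 °C
Reagents that add atoms: none
Why: Reductive removal of the auxiliary with LiBH4 (hydride attack at the exocyclic imide carbonyl) gives the C13 primary alcohol without epimerising C12 and returns the auxiliary for reuse.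

Step 4
Reactants: 7 (2S)-2-methylhept-6-yn-1-ol
Product: 8 (2S)-6-iodo-2-methylhept-6-en-1-ol
Conditions: NaI, Me3SiCl, H2O, MeCN, rt
Reagents that add atoms: sodium iodide, [Na+].[I-]
Why: Markovnikov hydroiodination of the terminal alkyne with hydrogen iodide generated in situ places iodine on the internal carbon C8 and so gives the 2-iodo-1-alkene needed for C7–C8 bond formation.

Step 5
Reactants: 8 (2S)-6-iodo-2-methylhept-6-en-1-ol
Product: 9 triethyl{[(2S)-6-iodo-2-methylhept-6-en-1-yl]oxy}silane (fragment A, C8–C13 with C19 and C20)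
Conditions: Et3SiCl, imidazole, CH2Cl2, 0 °C
Reagents that add atoms: chlorotriethylsilane, CC[Si](Cl)(CC)CC
Why: Standard silylation of a primary alcohol, in which the triethylsilyl ether is chosen because it survives steps 10 to 14 and can later be oxidised directly at C13.

Step 6
Reactants: 10 geranyl bromide, (2E)-1-bromo-3,7-dimethylocta-2,6-diene
Product: 11 6,7-epoxygeranyl bromide, 3-[(3E)-6-bromo-4-methylhex-3-en-1-yl]-2,2-dimethyloxirane (racemic at the oxirane CH)
Conditions: mCPBA (1.0 equiv), CH2Cl2, −20 → 0 °C
Reagents that add atoms: 3-chloroperoxybenzoic acid, O=C(OO)c1cccc(Cl)c1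
Why: Prilezhaev epoxidation is governed by alkene nucleophilicity, so the remote isopropylidene alkene reacts while C3=C4, deactivated by the allylic bromine, keeps the pure E geometry supplied by the geranyl skeleton.

Step 7
Reactants: 2 (S)-4-benzyl-1,3-oxazolidin-2-one; 12 methyl 4-chloro-4-oxobutanoate
Product: 13 methyl 4-[(4S)-4-benzyl-2-oxo-1,3-oxazolidin-3-yl]-4-oxobutanoate
Conditions: Et3N, DMAP (cat.), CH2Cl2, 0 °C → rt
Reagents that add atoms: none
Why: DMAP-catalysed N-acylation of the oxazolidinone by an acid chloride, which installs C14, C1, C15 and C16 with the methyl ester already in place.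

Step 8
Reactants: 13 methyl 4-[(4S)-4-benzyl-2-oxo-1,3-oxazolidin-3-yl]-4-oxobutanoate; 11 6,7-epoxygeranyl bromide
Product: 15 methyl (3S,5E)-3-{[(4S)-4-benzyl-2-oxo-1,3-oxazolidin-3-yl]carbonyl}-8-(3,3-dimethyloxiran-2-yl)-6-methyloct-5-enoate, via sodium Z-enolate 14 (not isolated)
Conditions: NaN(SiMe3)2, THF, −78 °C; then 11, −78 → −30 °C
Reagents that add atoms: none
Why: Evans asymmetric alkylation: only the more acidic imide α-CH2 is enolised, the chelated Z-enolate is attacked by the primary allylic bromide in an SN2 sense on the face opposite the benzyl group, and this sets C1 as S while the oxirane is inert at low temperature.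

Step 9
Reactants: 15 epoxy imide ester
Product: 17 methyl (3S,5E)-3-{[(4S)-4-benzyl-2-oxo-1,3-oxazolidin-3-yl]carbonyl}-6-methyl-9-oxonon-5-enoate (C7 aldehyde), via vicinal diol 16 (not isolated)
Conditions: H5IO6, THF–H2O, 0 °C
Reagents that add atoms: none
Why: Acid-promoted hydrolysis of the trisubstituted oxirane followed by Malaprade glycol cleavage in the same flask excises the isopropylidene carbons as acetone and unveils the C7 aldehyde without touching C3=C4, imide or ester.

Step 10
Reactants: 9 alkenyl iodide (fragment A); 17 C7 aldehyde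
Product: 19 methyl (3S,5E,14S)-3-{[(4S)-4-benzyl-2-oxo-1,3-oxazolidin-3-yl]carbonyl}-9-hydroxy-6,14-dimethyl-10-methylidene-15-(triethylsilyloxy)pentadec-5-enoate (C7 epimers), via alkenylchromium dichloride 18 (not isolated)
Conditions: CrCl2 (4 equiv), NiCl2 (2 mol %), DMF, rt
Reagents that add atoms: none
Why: Nozaki–Hiyama–Kishi coupling: nickel-catalysed activation of the carbon–iodine bond and transfer to chromium give an alkenylchromium species that adds only to the aldehyde, leaving imide, ester and silyl ether alone, and the uncontrolled C7 centre is levelled in step 11.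

Step 11
Reactants: 19 C7-epimeric allylic alcohols
Product: 20 methyl (3S,5E,14S)-3-{[(4S)-4-benzyl-2-oxo-1,3-oxazolidin-3-yl]carbonyl}-6,14-dimethyl-10-methylidene-9-oxo-15-(triethylsilyloxy)pentadec-5-enoate (C7 enone)
Conditions: Dess–Martin periodinane, pyridine, CH2Cl2, 0 °C → rt
Reagents that add atoms: none
Why: Dess–Martin oxidation of the secondary allylic alcohol under buffered conditions erases the uncontrolled C7 centre and gives the α-substituted enone without disturbing the silyl ether or C1.

Step 12
Reactants: 20 C7 enone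
Product: 21 the (9R)-9-hydroxy compound, that is 19 with C7 = R
Conditions: (S)-2-methyl-CBS-oxazaborolidine (0.5 equiv), catecholborane, toluene, −78 °C
Reagents that add atoms: none
Why: Corey–Bakshi–Shibata reduction: the ketone binds the (S)-oxazaborolidine anti to its larger 1-substituted vinyl arm (C8), so hydride reaches the face that gives the 7R carbinol, and the low temperature keeps imide, ester and alkenes untouched.

Step 13
Reactants: 21 (7R)-allylic alcohol
Product: 22 the (9R)-9-(tert-butyldimethylsilyloxy) imide ester (C7–OTBS, C13–OTES)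
Conditions: t-BuMe2SiOTf, 2,6-lutidine, CH2Cl2, −78 °C
Reagents that add atoms: tert-butyldimethylsilyl triflate, CC(C)(C)[Si](C)(C)OS(=O)(=O)C(F)(F)F
Why: Silylation of the hindered secondary allylic alcohol with the silyl triflate is fast at low temperature and gives an ether that outlasts the primary triethylsilyl ether and the titanium step.

Step 14
Reactants: 22 bis-silyl imide ester
Product: 23 methyl (3S,5E,9R,14S)-9-(tert-butyldimethylsilyloxy)-3-[(ethylsulfanyl)carbonyl]-6,14-dimethyl-10-methylidene-15-(triethylsilyloxy)pentadec-5-enoate (C14 thioester)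
Conditions: EtSH, n-BuLi, THF, 0 °C
Reagents that add atoms: ethanethiol, CCS
Why: Transacylation of the imide by lithium ethanethiolate at the exocyclic carbonyl keeps C14 at the acid oxidation level, which avoids a C14 alcohol that would lactonise onto the C16 ester, and the weakly basic thiolate should not epimerise C1.

Step 15
Reactants: 23 C14 thioester
Product: 24 methyl (3S,5E,9R,14S)-9-(tert-butyldimethylsilyloxy)-3-[(ethylsulfanyl)carbonyl]-6,14-dimethyl-10-methylidene-15-oxopentadec-5-enoate (C13 aldehyde)
Conditions: (COCl)2, DMSO, CH2Cl2, −78 → −40 °C; Et3N, −78 → 0 °C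
Reagents that add atoms: none
Why: Swern oxidation applied directly to the silyl ether: the chlorosulfonium salt attacks the unhindered primary Et3Si–O oxygen, chloride removes silicon and base-induced elimination gives the C13 aldehyde, whereas the hindered secondary t-BuMe2Si ether and the thioester do not react.

Step 16
Reactants: 24 C13 aldehyde thioester
Product: 25 methyl (3S,5E,9R,14S)-9-(tert-butyldimethylsilyloxy)-3-formyl-6,14-dimethyl-10-methylidene-15-oxopentadec-5-enoate (C13,C14-dialdehyde, 1S,7R,12S; used at once)
Conditions: Et3SiH, Pd/C (5 mol % Pd), acetone, rt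
Reagents that add atoms: none
Why: Fukuyama reduction: palladium inserts into the C–S bond of the thioester and Et3SiH delivers hydride, which stops at the C14 aldehyde under neutral conditions that spare the methyl ester, the C13 aldehyde, the hindered alkenes and the epimerisable centres C1 and C12.

Step 17
Reactants: 25 C13,C14-dialdehyde
Product: 27 (1S,3E,7R,12S,13R,14R)-7-(tert-butyldimethylsilyloxy)-13-hydroxy-17-norcembra-3,8(19)-dien-16,14-olide (cis-fused γ-lactone), via macrocyclic diol ester 26 (not isolated)
Conditions: TiCl3(DME)1.5, Zn–Cu, DME, reflux, 4 h; cool to 25 °C; 25 in DME by syringe pump over 30 h (final ca. 1 mM); aq K2CO3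
Reagents that add atoms: none
Why: Low-valent titanium transfers one electron to each aldehyde and the two titanium-bound ketyl radicals collapse on the metal to a titanium 13,14-diolate, while a temperature at or below 25 °C prevents the deoxygenation to the alkene that sets in at reflux. The closest known reaction type is the McMurry-type intramolecular pinacol coupling of dialdehydes under high dilution, which is established for 14-membered carbocycles. The carbocycle closes by radical–radical combination of C13 and C14 with both C–O bonds outside the forming ring (exo at each terminus), and the γ-lactone closes by 5-exo-trig addition–elimination of the C14 alkoxide on the C16 methyl ester, faster than the 6-exo alternative from O13, so that C13–OH stays free. C13 is controlled by Felkin–Anh 1,2-induction from C12 (bond formation anti to the C11 chain, 12S leading to 13R). C14 is tied to C13 by the preference of the titanium-bridged ketyl pair to hold its two carbon chains apart (threo), which with 13R means 14R and hence the cis-fused lactone, whereas C1 with its two similar CH2 arms adds only a weak bias. The step needs aldehyde-only reduction and ring closure over oligomerisation: the substrate holds no epoxide, enoate or free allylic alcohol, the ester, silyl ether and isolated alkenes are inert below reflux, and slow addition keeps the dialdehyde dilute.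

Step 18
Reactants: 27 13-hydroxy lactone
Product: 28 the 13-(triethylsilyloxy) derivative of 27
Conditions: Et3SiOTf, 2,6-lutidine, CH2Cl2, −78 → 0 °C
Reagents that add atoms: triethylsilyl triflate, CC[Si](CC)(CC)OS(=O)(=O)C(F)(F)F
Why: Silyl triflate silylation masks the hindered C13 hydroxyl, which would otherwise consume base and could translactonise during enolate formation.

Step 19
Reactants: 28 bis-silyl lactone
Product: 30 the 15-(dimethylaminomethyl) lactone (C15 epimers), via lithium lactone enolate 29 (not isolated)
Conditions: LiN(i-Pr)2, THF, −78 °C; Me2N=CH2 iodide, −78 °C → rt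
Reagents that add atoms: N,N-dimethylmethyleneiminium iodide (Eschenmoser's salt), C=[N+](C)C.[I-]
Why: Mannich-type aminomethylation of the lactone lithium enolate with Eschenmoser's salt introduces C17 at C15, the only enolisable position, and the C15 configuration is irrelevant because it is erased in step 20.

Step 20
Reactants: 30 Mannich base
Product: 32 (1S,3E,7R,12S,13R,14R)-7-(tert-butyldimethylsilyloxy)-13-(triethylsilyloxy)cembra-3,8(19),15(17)-trien-16,14-olide, via trimethylammonium iodide 31 (not isolated)
Conditions: MeI, CH2Cl2, rt; then DBU, rt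
Reagents that add atoms: none
Why: Exhaustive methylation of the amine and base-induced Hofmann-type β-elimination of trimethylamine give the conjugated C15=C17 exomethylene.

Step 21
Reactants: 32 bis-silyl α-methylene lactone
Product: 33 (1S,3E,7R,12S,13R,14R)-7,13-dihydroxycembra-3,8(19),15(17)-trien-16,14-olide
Conditions: HF·pyridine, pyridine, THF, 0 °C → rt
Reagents that add atoms: none
Why: Fluoride-driven cleavage of both silyl ethers under mildly acidic conditions avoids the basic media in which the α-methylene lactone could suffer conjugate addition or translactonisation.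

Step 22
Reactants: 33 diol
Product: 34 (1S,3E,7R,12S,13R,14R)-7,13-diacetoxycembra-3,8(19),15(17)-trien-16,14-olide
Conditions: Ac2O, DMAP (cat.), pyridine, CH2Cl2, rt
Reagents that add atoms: acetic anhydride, CC(=O)OC(C)=O
Why: DMAP-catalysed acetylation esterifies both secondary alcohols with retention at C7 and C13.

Step 23
Reactants: 34 diacetate
Product: 35 (1S,3R,4R,7R,12S,13R,14R)-7,13-diacetoxy-3,4-epoxycembra-8(19),15(17)-dien-16,14-olide (target)
Conditions: D-fructose-derived Shi ketone (0.5 equiv), KHSO5, K2CO3, Bu4NHSO4, Na2B4O7 buffer, MeCN–CH2(OMe)2–H2O, 0 °C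
Reagents that add atoms: potassium peroxymonosulfate, [K+].[O-]S(=O)(=O)OO
Why: Shi epoxidation: the chiral dioxirane from the D-fructose-derived ketone meets E-trisubstituted alkenes through a spiro transition state on the face that gives the (R,R)-oxirane (3R,4R), while the electron-poor C15=C17 enoate and the 1,1-disubstituted C8=C19 alkene, deactivated by its allylic acetate, react much more slowly.

Compound list
1 | hept-6-ynoic acid | C#CCCCCC(=O)O | starting material
2 | (S)-4-benzyl-1,3-oxazolidin-2-one | O=C1N[C@@H](Cc2ccccc2)CO1 | starting material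
3 | hept-6-ynoic pivalic anhydride | C#CCCCCC(=O)OC(=O)C(C)(C)C | intermediate
4 | (4S)-4-benzyl-3-(hept-6-ynoyl)-1,3-oxazolidin-2-one | C#CCCCCC(=O)N1[C@@H](Cc2ccccc2)COC1=O | intermediate
5 | sodium Z-enolate of 4 | C#CCCC/C=C(\[O-])N1[C@@H](Cc2ccccc2)COC1=O.[Na+] | intermediate
6 | (4S)-4-benzyl-3-[(2S)-2-methylhept-6-ynoyl]-1,3-oxazolidin-2-one | C#CCCC[C@H](C)C(=O)N1[C@@H](Cc2ccccc2)COC1=O | intermediate
7 | (2S)-2-methylhept-6-yn-1-ol | C#CCCC[C@H](C)CO | intermediate
8 | (2S)-6-iodo-2-methylhept-6-en-1-ol | C=C(I)CCC[C@H](C)CO | intermediate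
9 | triethyl{[(2S)-6-iodo-2-methylhept-6-en-1-yl]oxy}silane | C=C(I)CCC[C@H](C)CO[Si](CC)(CC)CC | intermediate
10 | geranyl bromide | CC(C)=CCC/C(C)=C/CBr | starting material
11 | 6,7-epoxygeranyl bromide (racemic) | CC1(C)OC1CC/C(C)=C/CBr | intermediate
12 | methyl 4-chloro-4-oxobutanoate | COC(=O)CCC(=O)Cl | starting material
13 | methyl 4-[(4S)-4-benzyl-2-oxo-1,3-oxazolidin-3-yl]-4-oxobutanoate | COC(=O)CCC(=O)N1[C@@H](Cc2ccccc2)COC1=O | intermediate
14 | sodium Z-enolate of 13 | COC(=O)C/C=C(\[O-])N1[C@@H](Cc2ccccc2)COC1=O.[Na+] | intermediate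
15 | epoxy imide ester (C1 = S) | CC1(C)OC1CC/C(C)=C/C[C@@H](CC(=O)OC)C(=O)N2[C@@H](Cc3ccccc3)COC2=O | intermediate
16 | vicinal diol from 15 | CC(C)(O)C(O)CC/C(C)=C/C[C@@H](CC(=O)OC)C(=O)N1[C@@H](Cc2ccccc2)COC1=O | intermediate
17 | C7 aldehyde imide ester | O=CCC/C(C)=C/C[C@@H](CC(=O)OC)C(=O)N1[C@@H](Cc2ccccc2)COC1=O | intermediate
18 | [(6S)-6-methyl-7-(triethylsilyloxy)hept-1-en-2-yl]chromium dichloride | CC[Si](CC)(CC)OC[C@@H](C)CCCC(=C)[Cr](Cl)Cl | intermediate
19 | allylic alcohol, C7 epimers | CC[Si](CC)(CC)OC[C@@H](C)CCCC(=C)C(O)CC/C(C)=C/C[C@@H](CC(=O)OC)C(=O)N1[C@@H](Cc2ccccc2)COC1=O | intermediate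
20 | C7 enone | CC[Si](CC)(CC)OC[C@@H](C)CCCC(=C)C(=O)CC/C(C)=C/C[C@@H](CC(=O)OC)C(=O)N1[C@@H](Cc2ccccc2)COC1=O | intermediate
21 | (7R)-allylic alcohol | CC[Si](CC)(CC)OC[C@@H](C)CCCC(=C)[C@H](O)CC/C(C)=C/C[C@@H](CC(=O)OC)C(=O)N1[C@@H](Cc2ccccc2)COC1=O | intermediate
22 | C7–OTBS, C13–OTES imide ester | CC[Si](CC)(CC)OC[C@@H](C)CCCC(=C)[C@H](O[Si](C)(C)C(C)(C)C)CC/C(C)=C/C[C@@H](CC(=O)OC)C(=O)N1[C@@H](Cc2ccccc2)COC1=O | intermediate
23 | C14 S-ethyl thioester | CC[Si](CC)(CC)OC[C@@H](C)CCCC(=C)[C@H](O[Si](C)(C)C(C)(C)C)CC/C(C)=C/C[C@@H](CC(=O)OC)C(=O)SCC | intermediate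
24 | C13 aldehyde, C14 thioester | O=C[C@@H](C)CCCC(=C)[C@H](O[Si](C)(C)C(C)(C)C)CC/C(C)=C/C[C@@H](CC(=O)OC)C(=O)SCC | intermediate
25 | C13,C14-dialdehyde with C16 methyl ester | O=C[C@@H](C)CCCC(=C)[C@H](O[Si](C)(C)C(C)(C)C)CC/C(C)=C/C[C@@H](CC(=O)OC)C=O | intermediate
26 | macrocyclic 13R,14R-diol methyl ester (present as its titanium diolate) | C=C1CCC[C@H](C)[C@@H](O)[C@H](O)[C@H](CC(=O)OC)C/C=C(\C)CC[C@H]1O[Si](C)(C)C(C)(C)C | intermediate
27 | 13-hydroxy macrocycle with saturated cis-lactone | C=C1CCC[C@H](C)[C@@H](O)[C@@H]2OC(=O)C[C@@H]2C/C=C(\C)CC[C@H]1O[Si](C)(C)C(C)(C)C | intermediate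
28 | 13-OTES, 7-OTBS lactone | C=C1CCC[C@H](C)[C@@H](O[Si](CC)(CC)CC)[C@@H]2OC(=O)C[C@@H]2C/C=C(\C)CC[C@H]1O[Si](C)(C)C(C)(C)C | intermediate
29 | lithium enolate of 28 | C=C1CCC[C@H](C)[C@@H](O[Si](CC)(CC)CC)[C@@H]2OC([O-])=C[C@@H]2C/C=C(\C)CC[C@H]1O[Si](C)(C)C(C)(C)C.[Li+] | intermediate
30 | 15-(dimethylaminomethyl) lactone | C=C1CCC[C@H](C)[C@@H](O[Si](CC)(CC)CC)[C@@H]2OC(=O)C(CN(C)C)[C@@H]2C/C=C(\C)CC[C@H]1O[Si](C)(C)C(C)(C)C | intermediate
31 | trimethylammonium iodide from 30 | C=C1CCC[C@H](C)[C@@H](O[Si](CC)(CC)CC)[C@@H]2OC(=O)C(C[N+](C)(C)C)[C@@H]2C/C=C(\C)CC[C@H]1O[Si](C)(C)C(C)(C)C.[I-] | intermediate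
32 | bis-silyl α-methylene lactone | C=C1CCC[C@H](C)[C@@H](O[Si](CC)(CC)CC)[C@@H]2OC(=O)C(=C)[C@@H]2C/C=C(\C)CC[C@H]1O[Si](C)(C)C(C)(C)C | intermediate
33 | 7,13-diol α-methylene lactone | C=C1CCC[C@H](C)[C@@H](O)[C@@H]2OC(=O)C(=C)[C@@H]2C/C=C(\C)CC[C@H]1O | intermediate
34 | 7,13-diacetate | C=C1CCC[C@H](C)[C@@H](OC(C)=O)[C@@H]2OC(=O)C(=C)[C@@H]2C/C=C(\C)CC[C@H]1OC(C)=O | intermediate
35 | CNP0323853.1 | C=C1CCC[C@H](C)[C@@H](OC(C)=O)[C@@H]2OC(=O)C(=C)[C@@H]2C[C@H]2O[C@]2(C)CC[C@H]1OC(C)=O | target

Total step count: 23. Longest linear sequence: 19 steps (steps 1–5 and 10–23).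

Steps most likely to fail

**Step 17.** The two ketyl radicals may combine with little regard for relative configuration (erythro instead of threo union). Intermolecular coupling may also compete with ring closure. The fallback sets out from 25 and comes back at 27. It no longer sets C13 in the C–C bond formation but by hydride delivery.
- The coupling of 25 is run as in step 17.
- The lactone fraction that is epimeric at C13, the (13S)-hydroxy lactone F1, is oxidised with Dess–Martin periodinane (pyridine, CH2Cl2) to the 13-oxo lactone F2.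
- F2 is reduced with LiBH(s-Bu)3 in THF at −78 °C.
- The non-chelating acyloxy oxygen on C14 is held perpendicular to the carbonyl (polar Felkin–Anh model). Hydride should therefore arrive anti to that oxygen and give the threo alcohol 27, which re-enters at step 18.

**Step 23.** The conformation of the 14-membered ring exposes mainly the outer face of C3=C4. This substrate bias may override the chiral dioxirane and give poor or reversed facial selectivity. The basic aqueous medium may also attack the acetates or the enoate. The fallback sets out from 34 and comes back at 35. It turns the same bias to use through a halohydrin.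
- NBS in aqueous DME at 0 °C forms the bromonium ion on the exposed face of the most nucleophilic alkene.
- Water opens it at the tertiary carbon C4 from the inner face to give the (3S,4R)-3-bromo-4-hydroxy diacetate F3.
- DBU in CH2Cl2 closes the oxirane by SN2 displacement at C3. This places oxygen on the face that direct epoxidation does not reach.

**Step 12.** Facial discrimination in the hydride transfer may be incomplete, since the two ketone arms differ less than aryl and methyl. This would leave a C7 epimer that lies far from C1 and C12 and is hard to separate. The fallback sets out from 19, comes back at 21 and replaces steps 11 and 12 by a Sharpless kinetic resolution.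
- Conditions are Ti(OiPr)4, L-(+)-diisopropyl tartrate, t-BuOOH (0.6 equiv), 4 Å molecular sieves, CH2Cl2, −20 °C.
- The 7S epimer is the fast-reacting one and is converted into the polar (7S,8R)-8,19-epoxy alcohol F4, which chromatography removes.
- The slow-reacting 7R epimer is 21.
- The same treatment can also upgrade material obtained from step 12.

Further compounds
F1 | step 17 | (13S)-hydroxy lactone, 13-epi-27 | C=C1CCC[C@H](C)[C@H](O)[C@@H]2OC(=O)C[C@@H]2C/C=C(\C)CC[C@H]1O[Si](C)(C)C(C)(C)C
F2 | step 17 | 13-oxo lactone | C=C1CCC[C@H](C)C(=O)[C@@H]2OC(=O)C[C@@H]2C/C=C(\C)CC[C@H]1O[Si](C)(C)C(C)(C)C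
F3 | step 23 | (3S,4R)-3-bromo-4-hydroxy diacetate | C=C1CCC[C@H](C)[C@@H](OC(C)=O)[C@@H]2OC(=O)C(=C)[C@@H]2C[C@H](Br)[C@](C)(O)CC[C@H]1OC(C)=O
F4 | step 12 | (7S,8R)-8,19-epoxy alcohol from the 7S epimer of 19 | O[C@@H](CC/C(C)=C/C[C@@H](CC(=O)OC)C(=O)N1[C@@H](Cc2ccccc2)COC1=O)[C@@]3(CCC[C@H](C)CO[Si](CC)(CC)CC)CO3
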